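**Plan**
- Retrosynthesis: the three acetates come off last. The γ-lactone is cut at O–C7 and C17–C8, giving a ten-membered α-bromo ketone plus acrylate. The carbocycle is cut at C7–C8 (sulfone/ester acylation), then at C1–C2 and C9–C10 (three-component Michael–aldol).
- Forward: the cyclohexane comes from enone 3 and the Z-alkene chain from nerol. The ten-membered ring closes in step 13, the spiro-epoxide is made in step 14, the lactone in step 17, and the acetates in step 19.
- Enabling feature: C7 is both α to the C8 ketone and allylic to C5=C6, so it is SN2-active and configurationally labile. The C8 carbonyl is its direct neighbour, so an acrylate O–C–C unit can bridge C7 and C8 as a five-membered lactone fused to the ten-membered ring.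
- Stereochemistry: C9 from the (5S,6S)-butane-2,3-diacetal glycolate; C10 and C1 from the Michael–aldol step; C14 and C2 from equatorial then chelation-controlled hydride delivery; C11 from α-face epoxidation opposite the axial C1 methyl; C7, C8 and C17 in the key step; the Z-alkene from nerol.

Key step: step 17

Assumptions: (i) lactone 8, the butane-2,3-diacetal of glycolic acid, is taken as a purchasable reagent. (ii) Briarane numbering (C1–C20) is used in names and explanations. (iii) C7 is drawn without configuration in 17, 18 and 20 because it is epimerisable or an epimer mixture there.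

Step 1
Reactants: 1 1,4-dioxaspiro[4.5]dec-6-en-8-one
Product: 2 7-iodo-1,4-dioxaspiro[4.5]dec-6-en-8-one
Conditions: I2, pyridine, CH2Cl2, 0 °C → rt
Reagents that add atoms: iodine, II
Why: α-Iodination of the enone by pyridine-mediated addition–elimination (Johnson iodination) should place iodine on the α-vinyl carbon and leave the ketal alone.

Step 2
Reactants: 2 7-iodo-1,4-dioxaspiro[4.5]dec-6-en-8-one
Product: 3 7-methyl-1,4-dioxaspiro[4.5]dec-6-en-8-one
Conditions: MeB(OH)2, Pd(dppf)Cl2 (5 mol %), K2CO3, dioxane/H2O, 80 °C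
Reagents that add atoms: methylboronic acid, CB(O)O
Why: Suzuki–Miyaura methylation of the α-iodoenone should give the 2-methyl enone (future C14 ketone, C1 methyl, C10 β-carbon, C11 ketal) under conditions the ketal tolerates.

Step 3
Reactants: 4 nerol
Product: 5 neryl chloride
Conditions: NCS, Me2S, CH2Cl2, −40 → 0 °C
Reagents that add atoms: N-chlorosuccinimide, O=C1CCC(=O)N1Cl
Why: Corey–Kim chlorination should convert the allylic alcohol into the primary chloride without allylic transposition or loss of the Z geometry.

Step 4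
Reactants: 5 neryl chloride
Product: 6 neryl phenyl sulfone
Conditions: PhSO2Na, DMF, rt
Reagents that add atoms: sodium benzenesulfinate, [Na+].[O-]S(=O)c1ccccc1
Why: SN2 S-alkylation of the sulfinate at the primary allylic carbon should install the sulfone that later makes C7 an α-selective allyl anion.

Step 5
Reactants: 6 neryl phenyl sulfone
Product: 7 (Z)-4-methyl-6-(phenylsulfonyl)hex-4-enal
Conditions: O3 (1.0 equiv), pyridine, CH2Cl2, −78 °C; Me2S
Reagents that add atoms: ozone, [O-][O+]=O
Why: Chemoselective ozonolysis should cleave the electron-rich remote isopropylidene alkene and spare the alkene deactivated by the allylic sulfone, giving the C2 aldehyde with the C3–C7 chain.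

Step 6
Reactants: 8 (5S,6S)-5,6-dimethoxy-5,6-dimethyl-1,4-dioxan-2-one, 3 7-methyl-1,4-dioxaspiro[4.5]dec-6-en-8-one, 7 (Z)-4-methyl-6-(phenylsulfonyl)hex-4-enal
Product: 10 Michael–aldol adduct, via lithium enolate 9 (not isolated)
Conditions: 8, LiHMDS, THF, −78 °C; 3, −78 → −40 °C; 7, −78 °C; AcOH, −78 °C
Reagents that add atoms: none
Why: In this Michael–aldol three-component coupling the lithium enolate of 8 should add 1,4 to 3 from its face anti to the axial C5 methoxy group (sets C9), the closed Li-bridged transition state should fix the enone face (C10), and the tetrasubstituted enolate 9 should take up aldehyde 7 anti to the new C10 substituent (quaternary C1), the C2 carbinol configuration being irrelevant because it is oxidised in step 7.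

Step 7
Reactants: 10 Michael–aldol adduct
Product: 11 C2,C14-diketone
Conditions: Dess–Martin periodinane, CH2Cl2, rt
Reagents that add atoms: none
Why: Dess–Martin oxidation under neutral conditions should give the non-enolisable β-diketone without retro-aldol cleavage at the quaternary C1.

Step 8
Reactants: 11 C2,C14-diketone
Product: 12 C2,C14-syn-diol
Conditions: L-Selectride (2.4 equiv), THF, −78 → −50 °C; AcOH, −78 °C
Reagents that add atoms: none
Why: The bulky borohydride should attack the C14 ring ketone equatorially to give the axial alkoxide cis to the C1 acyl group, and the lithium chelate between that alkoxide and the C2 ketone then leaves open only the face flanked by the C1 methyl (the other is covered by the cyclohexane ring), so this chelation-controlled reduction of a β-alkoxy ketone should give the target configurations at C14 and C2.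

Step 9
Reactants: 12 C2,C14-syn-diol
Product: 13 C2,C14-di-tert-butylsilylene
Conditions: t-Bu2Si(OTf)2, 2,6-lutidine, CH2Cl2, 0 °C → rt
Reagents that add atoms: di-tert-butylsilyl bis(trifluoromethanesulfonate), CC(C)(C)[Si](OS(=O)(=O)C(F)(F)F)(OS(=O)(=O)C(F)(F)F)C(C)(C)C
Why: Silylene formation should tie the hindered syn-1,3-diol into a six-membered dioxasilinane that resists the acid of step 10 and the bases of steps 13 and 16.

Step 10
Reactants: 13 C2,C14-di-tert-butylsilylene
Product: 14 C9-hydroxy methyl ester C11-ketone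
Conditions: HCl (1.25 M in MeOH), 0 °C → rt; then 1 M aq. HCl, THF, rt
Reagents that add atoms: methanol, CO; water, O
Why: Acid-catalysed methanolysis of the diacetal lactone and hydrolysis of the dioxolane should release the C9 hydroxy methyl ester and the C11 ketone in one operation, and C10, now α to the ketone, can only relax to the desired trans-diequatorial arrangement.

Step 11
Reactants: 14 C9-hydroxy methyl ester C11-ketone
Product: 15 C9-O-TBS methyl ester C11-ketone
Conditions: TBSOTf (1.3 equiv), 2,6-lutidine, CH2Cl2, −78 °C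
Reagents that add atoms: tert-butyldimethylsilyl trifluoromethanesulfonate, CC(C)(C)[Si](C)(C)OS(=O)(=O)C(F)(F)F
Why: Silylation of the secondary C9 alcohol should block β-elimination and lactonisation in the following steps.

Step 12
Reactants: 15 C9-O-TBS methyl ester C11-ketone
Product: 16 C11-methylene ester sulfone
Conditions: Zn, CH2Br2, TiCl4, THF/CH2Cl2, 0 °C → rt
Reagents that add atoms: dibromomethane, BrCBr
Why: Takai–Lombardo methylenation is non-basic and should convert only the ketone, not the ester, without epimerising C10 or eliminating the β-silyloxy group.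

Step 13
Reactants: 16 C11-methylene ester sulfone
Product: 17 ten-membered β-keto sulfone
Conditions: LiHMDS (2.2 equiv), THF (2 mM, slow addition of 16), −78 → 0 °C; AcOH
Reagents that add atoms: none
Why: Intramolecular Claisen-type acylation of the α-selective allylic sulfone carbanion by the methyl ester should close the ten-membered ring at C7–C8, driven by deprotonation of the β-keto sulfone formed, with the Z-alkene and the trans-diequatorial ring junction preorganising the chain ends.

Step 14
Reactants: 17 ten-membered β-keto sulfone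
Product: 18 11,20-epoxy β-keto sulfone
Conditions: mCPBA (1.1 equiv), CH2Cl2, 0 °C
Reagents that add atoms: 3-chloroperoxybenzoic acid, OOC(=O)c1cccc(Cl)c1
Why: In this Prilezhaev epoxidation the exocyclic 1,1-disubstituted alkene should react in preference to C5=C6, which is deactivated by the allylic sulfonyl and keto groups, and from the α-face opposite the axial C1 methyl, giving the spiro-epoxide with equatorial oxygen as in the target.

Step 15
Reactants: 18 11,20-epoxy β-keto sulfone
Product: 19 ten-membered β,γ-unsaturated ketone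
Conditions: SmI2 (2.5 equiv), THF/MeOH, −78 °C
Reagents that add atoms: none
Why: Reductive desulfonylation of the β-keto sulfone (ketyl formation, loss of sulfinate, C7-protonation of the samarium dienolate) should leave the Z C5=C6 alkene out of conjugation and the epoxide untouched.

Step 16
Reactants: 19 ten-membered β,γ-unsaturated ketone
Product: 20 C7-bromo ketone
Conditions: LiHMDS (1.1 equiv), THF, −78 °C; NBS, −78 °C; AcOH
Reagents that add atoms: N-bromosuccinimide, O=C1CCC(=O)N1Br
Why: Kinetic deprotonation should occur at the allylic C7 and not at the silyloxy-bearing C9, and α-bromination of the lithium dienolate should give the bromide as a C7 epimer mixture, which is acceptable because step 17 is designed to converge.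

Step 17
Reactants: 20 C7-bromo ketone, 21 potassium acrylate
Product: 24 silyl-protected hydroxy lactone, via α-acryloyloxy ketone 22 (not isolated), via O-silyl aldolate 23 (not isolated)
Conditions: 21 (1.5 equiv), 18-crown-6 (10 mol %), n-Bu4NBr (10 mol %), DMF, 0 °C → rt; then THF, Cu(OAc)2·H2O (5 mol %), rac-BINAP (5 mol %), (HMe2Si)2O, rt; NH4F, MeOH, 0 °C
Reagents that add atoms: none
Why: Proposed new method: the carboxylate of 21 should displace bromide from C7 (SN2 with inversion at a carbon both α to the C8 ketone and allylic to C5=C6) to give 22, and Cu–H then adds to the acrylate β-carbon to form a chelated (Z)-copper enolate that attacks the C8 ketone, so the acrylate acts as an O–C–C linchpin; the closest known reactions are carboxylate alkylation by α-halo ketones and the Cu(I)/bisphosphine/siloxane reductive aldol cyclisation of keto acrylates to β-hydroxy lactones, here merged in one flask and made stereoconvergent. The five-membered lactone closes in the aldol event, formally 5-(enolendo)-exo-trig, a mode that metal-templated enolates manage in Dieckmann and Reformatsky closures of five-membered lactones. C7: the epimeric bromides interconvert by bromide exchange and 22 enolises at the doubly activated C7–H under the excess carboxylate, so the irreversible aldol should drain both pools through the 7S ester (Curtin–Hammett), the epimer expected to reach C8 with C6 held anti to C9 across C7–C8. C8: the tether delivers the enolate to the carbonyl face syn to the C7 oxygen, which in that extended ring conformation gives the 8S alcohol trans to H-7. C17: the chair-like chelate of the (Z)-enolate should place the methyl cis to the new hydroxyl (17R). The step needs O-alkylation by SN2 and not SN2′ (the tertiary C5 is hindered), conjugate reduction in preference to ketone reduction (the acrylate is the better Cu–H acceptor), and survival of the epoxide and silyl ethers (neutral conditions until the cold NH4F work-up that frees the C8 hydroxyl from 23).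

Step 18
Reactants: 24 silyl-protected hydroxy lactone
Product: 25 C2,C9,C14-triol lactone
Conditions: TBAF, AcOH (1:1), THF, rt
Reagents that add atoms: none
Why: Fluoride-mediated desilylation buffered with acetic acid should cleave the silylene and the silyl ether without opening the epoxide or causing retro-aldol of the β-hydroxy lactone.

Step 19
Reactants: 25 C2,C9,C14-triol lactone
Product: 26 target
Conditions: Ac2O, pyridine, DMAP (cat.), CH2Cl2, 0 °C → rt
Reagents that add atoms: acetic anhydride, CC(=O)OC(C)=O
Why: DMAP-catalysed acetylation should esterify the three secondary alcohols while the tertiary C8 hydroxyl is too hindered to react.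

**Compound list**
1 | 1,4-dioxaspiro[4.5]dec-6-en-8-one | O=C1CCC2(OCCO2)C=C1 | starting material
2 | 7-iodo-1,4-dioxaspiro[4.5]dec-6-en-8-one | O=C1CCC2(OCCO2)C=C1I | intermediate
3 | 7-methyl-1,4-dioxaspiro[4.5]dec-6-en-8-one | O=C1CCC2(OCCO2)C=C1C | intermediate
4 | nerol, (Z)-3,7-dimethylocta-2,6-dien-1-ol | CC(C)=CCC/C(C)=C\CO | starting material
5 | neryl chloride, (Z)-1-chloro-3,7-dimethylocta-2,6-diene | CC(C)=CCC/C(C)=C\CCl | intermediate
6 | neryl phenyl sulfone, (Z)-[(3,7-dimethylocta-2,6-dien-1-yl)sulfonyl]benzene | CC(C)=CCC/C(C)=C\CS(=O)(=O)c1ccccc1 | intermediate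
7 | (Z)-4-methyl-6-(phenylsulfonyl)hex-4-enal (C2 aldehyde, C7 sulfone) | O=CCC/C(C)=C\CS(=O)(=O)c1ccccc1 | intermediate
8 | (5S,6S)-5,6-dimethoxy-5,6-dimethyl-1,4-dioxan-2-one | O=C1CO[C@](C)(OC)[C@@](C)(OC)O1 | starting material
9 | lithium C14-enolate of the Michael adduct of 8 and 3 (C9 R, C10 as in 26) | [Li+].[O-]C1=C(C)[C@@H]([C@H]3O[C@](C)(OC)[C@@](C)(OC)OC3=O)C2(OCCO2)CC1 | intermediate (not isolated)
10 | Michael–aldol adduct: C14 ketone, C11 dioxolane, C10 bearing the (3R,5S,6S)-dioxanone (C9, C8), quaternary C1 bearing methyl and the C2 carbinol chain to the C7 sulfone; C1, C9, C10 as in 26, C2 carbinol as formed (drawn as the expected anti-aldol epimer) | O=C1CCC2(OCCO2)[C@H]([C@H]3O[C@](C)(OC)[C@@](C)(OC)OC3=O)[C@@]1(C)[C@@H](O)CC/C(C)=C\CS(=O)(=O)c1ccccc1 | intermediate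
11 | C2,C14-diketone of 10 | O=C1CCC2(OCCO2)[C@H]([C@H]3O[C@](C)(OC)[C@@](C)(OC)OC3=O)[C@@]1(C)C(=O)CC/C(C)=C\CS(=O)(=O)c1ccccc1 | intermediate
12 | C2,C14-syn-diol (C14 hydroxyl axial and trans to the C1 methyl; C2 as in 26) | O[C@H]1CCC2(OCCO2)[C@H]([C@H]3O[C@](C)(OC)[C@@](C)(OC)OC3=O)[C@@]1(C)[C@H](O)CC/C(C)=C\CS(=O)(=O)c1ccccc1 | intermediate
13 | C2,C14-O-di-tert-butylsilylene of 12 | CC(C)(C)[Si]4(C(C)(C)C)O[C@H]1CCC2(OCCO2)[C@H]([C@H]3O[C@](C)(OC)[C@@](C)(OC)OC3=O)[C@@]1(C)[C@H](O4)CC/C(C)=C\CS(=O)(=O)c1ccccc1 | intermediate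
14 | silylene-protected C11 ketone with (9R)-hydroxy C8 methyl ester | CC(C)(C)[Si]4(C(C)(C)C)O[C@H]1CCC(=O)[C@H]([C@@H](O)C(=O)OC)[C@@]1(C)[C@H](O4)CC/C(C)=C\CS(=O)(=O)c1ccccc1 | intermediate
15 | C9-O-TBS ether of 14 | CC(C)(C)[Si]4(C(C)(C)C)O[C@H]1CCC(=O)[C@H]([C@@H](O[Si](C)(C)C(C)(C)C)C(=O)OC)[C@@]1(C)[C@H](O4)CC/C(C)=C\CS(=O)(=O)c1ccccc1 | intermediate
16 | C11 exocyclic methylene analogue of 15 (C8 methyl ester, C7 sulfone) | CC(C)(C)[Si]4(C(C)(C)C)O[C@H]1CCC(=C)[C@H]([C@@H](O[Si](C)(C)C(C)(C)C)C(=O)OC)[C@@]1(C)[C@H](O4)CC/C(C)=C\CS(=O)(=O)c1ccccc1 | intermediate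
17 | trans-fused 6/10 bicycle: C8 ketone, C7 phenylsulfonyl, (5Z)-alkene, C11 methylene, C9-OTBS, C2,C14-silylene | CC(C)(C)[Si]4(C(C)(C)C)O[C@H]1CCC(=C)[C@@H]2[C@@H](O[Si](C)(C)C(C)(C)C)C(=O)C(/C=C(/C)CC[C@@H](O4)[C@@]12C)S(=O)(=O)c1ccccc1 | intermediate
18 | 11,20-epoxide of 17 (epoxide oxygen α, as in 26) | CC(C)(C)[Si]4(C(C)(C)C)O[C@H]1CC[C@]2(CO2)[C@@H]2[C@@H](O[Si](C)(C)C(C)(C)C)C(=O)C(/C=C(/C)CC[C@@H](O4)[C@@]12C)S(=O)(=O)c1ccccc1 | intermediate
19 | desulfonylated (5Z)-β,γ-unsaturated C8 ketone | CC(C)(C)[Si]4(C(C)(C)C)O[C@H]1CC[C@]2(CO2)[C@@H]2[C@@H](O[Si](C)(C)C(C)(C)C)C(=O)C/C=C(/C)CC[C@@H](O4)[C@@]12C | intermediate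
20 | C7-bromo derivative of 19 (C7 epimers) | CC(C)(C)[Si]4(C(C)(C)C)O[C@H]1CC[C@]2(CO2)[C@@H]2[C@@H](O[Si](C)(C)C(C)(C)C)C(=O)C(Br)/C=C(/C)CC[C@@H](O4)[C@@]12C | intermediate
21 | potassium acrylate | [K+].[O-]C(=O)C=C | starting material
22 | (7S)-7-acryloyloxy C8 ketone (productive epimer shown) | CC(C)(C)[Si]4(C(C)(C)C)O[C@H]1CC[C@]2(CO2)[C@@H]2[C@@H](O[Si](C)(C)C(C)(C)C)C(=O)[C@H](/C=C(/C)CC[C@@H](O4)[C@@]12C)OC(=O)C=C | intermediate (not isolated)
23 | C8-O-(1,1,3,3-tetramethyldisiloxanyl) ether of 24 | CC(C)(C)[Si]4(C(C)(C)C)O[C@H]1CC[C@]2(CO2)[C@@H]2[C@@H](O[Si](C)(C)C(C)(C)C)[C@@]3(O[Si](C)(C)O[SiH](C)C)[C@H](/C=C(/C)CC[C@@H](O4)[C@@]12C)OC(=O)[C@@H]3C | intermediate (not isolated)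
24 | (7S,8S,17R)-8-hydroxy-17-methyl γ-lactone with C9-OTBS and C2,C14-silylene | CC(C)(C)[Si]4(C(C)(C)C)O[C@H]1CC[C@]2(CO2)[C@@H]2[C@@H](O[Si](C)(C)C(C)(C)C)[C@@]3(O)[C@H](/C=C(/C)CC[C@@H](O4)[C@@]12C)OC(=O)[C@@H]3C | intermediate
25 | tri-O-deacetyl derivative of the target (2,9,14-triol) | O[C@H]1CC[C@]2(CO2)[C@@H]2[C@@H](O)[C@@]3(O)[C@H](/C=C(/C)CC[C@@H](O)[C@@]12C)OC(=O)[C@@H]3C | intermediate
26 | target | CC(=O)O[C@H]1CC[C@]2(CO2)[C@@H]2[C@@H](OC(C)=O)[C@@]3(O)[C@H](/C=C(/C)CC[C@@H](OC(C)=O)[C@@]12C)OC(=O)[C@@H]3C | target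

**Step count and risks**
Total steps: 19. Longest linear sequence: 17 steps (4 → 26; steps 3–5, then 6–19).

Steps most likely to fail:

1. Step 17 (proposed new method). Epimerisation at C7 may be too slow for convergence, giving C7-epimeric lactones, or enolisation may move the alkene into conjugation with the ketone. Fallback by known chemistry, setting out from 19: α-hydroxylation of the lithium enolate with 2-(phenylsulfonyl)-3-phenyloxaziridine should give the (7S)-7-hydroxy ketone F1 after chromatographic removal of the 7R epimer. Acylation with 2-bromopropanoyl bromide and pyridine should give the 7-O-(2-bromopropanoyl) ester F2. An SmI2-mediated intramolecular Reformatsky reaction at −78 °C should then close the lactone through a chelated samarium enolate, returning to the route at 24.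

2. Step 13. Intermolecular acylation and proton transfer may outrun the medium-ring closure, because the ester is a weak electrophile for a ten-membered cyclisation. Fallback, setting out from 16: DIBAL-H at −78 °C should reduce the ester to the C8 aldehyde F3. Addition of its sulfone carbanion to the aldehyde (LiHMDS, high dilution) should give the macrocyclic β-hydroxy sulfone F4. Dess–Martin oxidation then returns to the route at 17.

3. Step 6. 1,2-Addition or retro-Michael reaction at the hindered β-carbon, or poor facial selectivity in the lithium-bridged transition state, may erode yield and the C10/C1 configuration. Fallback, setting out from 8: silylation of the lithium enolate with TBSCl should give the O-TBS ketene acetal F5. Its Mukaiyama–Michael addition to 3 (TBSOTf cat., CH2Cl2, −78 °C, open transition state) should give the TBS enol ether of the Michael adduct F6. A BF3·OEt2-mediated Mukaiyama aldol reaction with 7 then returns to the route at 10.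

**Further compounds**
F1 | step 17 | (7S)-7-hydroxy C8 ketone (C9-OTBS, C2,C14-silylene, 11,20-epoxide) | CC(C)(C)[Si]4(C(C)(C)C)O[C@H]1CC[C@]2(CO2)[C@@H]2[C@@H](O[Si](C)(C)C(C)(C)C)C(=O)[C@H](/C=C(/C)CC[C@@H](O4)[C@@]12C)O
F2 | step 17 | 7-O-(2-bromopropanoyl) ester of F1 | CC(C)(C)[Si]4(C(C)(C)C)O[C@H]1CC[C@]2(CO2)[C@@H]2[C@@H](O[Si](C)(C)C(C)(C)C)C(=O)[C@H](/C=C(/C)CC[C@@H](O4)[C@@]12C)OC(=O)C(C)Br
F3 | step 13 | C8 aldehyde corresponding to ester 16 | CC(C)(C)[Si]4(C(C)(C)C)O[C@H]1CCC(=C)[C@H]([C@@H](O[Si](C)(C)C(C)(C)C)C=O)[C@@]1(C)[C@H](O4)CC/C(C)=C\CS(=O)(=O)c1ccccc1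
F4 | step 13 | ten-membered 8-hydroxy-7-phenylsulfonyl carbocycle | CC(C)(C)[Si]4(C(C)(C)C)O[C@H]1CCC(=C)[C@@H]2[C@@H](O[Si](C)(C)C(C)(C)C)C(O)C(/C=C(/C)CC[C@@H](O4)[C@@]12C)S(=O)(=O)c1ccccc1
F5 | step 6 | O-TBS ketene acetal of 8 | CC(C)(C)[Si](C)(C)OC1=CO[C@](C)(OC)[C@@](C)(OC)O1
F6 | step 6 | C14 TBS enol ether of the Michael adduct of 8 and 3 | CC(C)(C)[Si](C)(C)OC1=C(C)[C@@H]([C@H]3O[C@](C)(OC)[C@@](C)(OC)OC3=O)C2(OCCO2)CC1
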